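The data were computed with constants of no real substance; the scatter is artificial.

Take conversion from the substrate, not from the target: what is bound to the catalyst counts as converted.

- alpha: substrate 1.2 M; reagent 2.4 M; free catalyst 60 mM; the very flask that is asked about, followed so far
- flask: substrate 1.2 M; reagent 2.40 M; free catalyst 60 mM

alpha run (percent of the substrate charged)

| time / h | target / % | substrate / % |
|---|---|---|
| 2.50 | 11 | 87 |
| 8.00 | 30 | 66 |
| 15.0 | 49 | 51 |
| 20.0 | 54 | 42 |
| 30.0 | 66 | 34 |

(standard deviation of a reading: 1.5 percentage points)

- factor on the rate of making target when 20 % of the substrate are converted if free catalyst is charged twice over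
- factor on the rate when 20 % of the substrate are converted if free catalyst is charged at 300 mM instead

- what may be going on: reagent + catalyst intermediate A -> catalyst intermediate B; substrate + free catalyst <-> catalyst intermediate A; catalyst intermediate B -> free catalyst + target; reagent + free catalyst -> spent catalyst
- no earlier run changes the charge of free catalyst; that part of a forecast is a guess
- what is bound to the catalyst counts as converted

I hand over this flask with reagent charged above substrate, so substrate is the limiting reagent. I carry one number, 5.00 %, the catalyst load: the catalyst charged as a fraction of the substrate charged. Each intermediate carries one substrate, so substrate plus target can fall short of the charge by that much and no further. At 8.00 h this flask's readings fall short by 4 percentage points, inside the load, with 1.5 points on each reading. Expect the gap to stay inside the load when you come.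

Leave the catalyst charge alone; no earlier run changes it, so what follows is a guess.

At fixed conversion about the same substrate and reagent remain, so I let the rate follow the catalyst: about 2 on doubling, and 5.00 at 300 mM. But that second flask has a load of 25.0 %, above the 20 % mark, so the mark can be met partly on the catalyst. I stand under 5.00 there, and under the forecast. The forecast says 2.05 (1.9 to 2.3) and 5 (4.2 to 5.7), holding that “the intermediates take up a real share of the 20%”.

The simulation gives 2.25 and 4.73, both within the forecast's ranges.

    reagent + catalyst intermediate A → catalyst intermediate B (k = 1.10 M⁻¹ h⁻¹)
    substrate + free catalyst ⇌ catalyst intermediate A (K = 5.80 M⁻¹, k = 3.90 M⁻¹ h⁻¹)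
    catalyst intermediate B → free catalyst + target (k = 3.50 h⁻¹)
    reagent + free catalyst → spent catalyst (k = 0.0660 M⁻¹ h⁻¹)

At 0.250 d the two intermediates in this flask hold 2.48 % of the substrate charge, inside the load. The flask with the load of 25.0 % gives 4.73, under 5.00. The doubled flask gives 2.25, above 2, and catalyst death is at most the largest single effect behind that. In the run without the turning of reagent + free catalyst into spent catalyst, the apparent order in free catalyst at 20 % conversion falls from 1.2 to 1.0.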